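**Retrosynthetic overview**

1. The last bond made is the exocyclic C2–NH of the imidazole to C4 of the dehydrohydantoin ring, by condensing the free 2-aminoimidazole with silyl-activated 1-methylparabanic acid; the phenol is unmasked by benzyl ether hydrogenolysis just before.
2. The strategy rests on the 2-aminoimidazole ring (N1-methyl, C2-amino, N3, C4, C5). Its C4–CH2–(4-methoxyphenyl) arm is treated as a latent aryl alkyne on C5, so the N3–C4 bond is cut back to a di-Boc propargylguanidine that closes by AgNO3-catalysed 5-exo-dig hydroamination; acid then removes the Boc groups and moves the exocyclic alkene into the ring.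
3. The propargylguanidine comes from a three-component aldehyde–amine–alkyne coupling of an arylacetaldehyde, N-allylmethylamine (a methylamine surrogate) and 4-ethynylanisole, followed by N-deallylation and guanylation; N1-methyl and both benzylic arms are fixed before ring closure.
4. The arylacetaldehyde derives from 2,3-dimethoxyphenol by O-allylation, aromatic Claisen rearrangement to C6, O-benzylation and oxidative alkene cleavage.
5. Ring order: both benzene rings are bought, the imidazole ring is closed in step 8 and aromatised in step 9, and the dehydrohydantoin ring is attached intact in step 11.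

Key step: step 8

Remark: the target is achiral, so the stereocentre created in step 5 is carried racemic and is erased in step 9; catalyst-bound species of catalytic cycles (copper acetylide, π-allylpalladium, vinylsilver, osmate ester) are described in words and carry no number.

**Route**

Step 1
Reactants: 1 2,3-dimethoxyphenol; 2 allyl bromide
Product: 3 1-(allyloxy)-2,3-dimethoxybenzene
Conditions: K2CO3, acetone, reflux
Reagents that add atoms: allyl bromide 2, C=CCBr
Why: Williamson O-alkylation of the phenoxide by a primary allylic bromide (SN2) should proceed cleanly on this unhindered phenol.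

Step 2
Reactants: 3 1-(allyloxy)-2,3-dimethoxybenzene
Product: 5 6-allyl-2,3-dimethoxyphenol, via dienone 4 (not isolated)
Conditions: N,N-diethylaniline, 200 °C, Ar
Reagents that add atoms: none
Why: The aromatic Claisen rearrangement ([3,3]-sigmatropic shift) can only deliver the allyl group to C6, the single unsubstituted ortho position, and dienone 4 then tautomerises to the phenol.

Step 3
Reactants: 5 6-allyl-2,3-dimethoxyphenol; 6 benzyl bromide
Product: 7 1-allyl-2-(benzyloxy)-3,4-dimethoxybenzene
Conditions: K2CO3, DMF, 60 °C
Reagents that add atoms: benzyl bromide 6, BrCc1ccccc1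
Why: Williamson etherification installs a benzyl ether that should survive the copper, palladium, mercury, silver and acid steps and is removed by hydrogenolysis only after the alkyne has been consumed.

Step 4
Reactants: 7 1-allyl-2-(benzyloxy)-3,4-dimethoxybenzene
Product: 9 2-[2-(benzyloxy)-3,4-dimethoxyphenyl]acetaldehyde, via diol 8 (not isolated)
Conditions: OsO4 (2 mol %), NaIO4, 2,6-lutidine, dioxane/H2O, rt; used crude
Reagents that add atoms: osmium tetroxide, O=[Os](=O)(=O)=O (delivers the oxygen and is re-formed by sodium periodate, [Na+].[O-][I](=O)(=O)=O)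
Why: Lemieux–Johnson oxidation (OsO4-catalysed dihydroxylation of the terminal alkene, then periodate glycol cleavage) should give the arylacetaldehyde without touching the electron-rich arene, with 2,6-lutidine suppressing over-oxidation.

Step 5
Reactants: 9 2-[2-(benzyloxy)-3,4-dimethoxyphenyl]acetaldehyde; 10 N-allylmethylamine; 11 4-ethynylanisole
Product: 13 N-allyl-1-[2-(benzyloxy)-3,4-dimethoxyphenyl]-4-(4-methoxyphenyl)-N-methylbut-3-yn-2-amine (racemic), via iminium ion 12 (not isolated)
Conditions: CuBr (10 mol %), 4 Å MS, MeCN, rt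
Reagents that add atoms: N-allylmethylamine 10, CNCC=C; 4-ethynylanisole 11, COc1ccc(C#C)cc1
Why: In this CuBr-catalysed (monovalent copper) three-component aldehyde–amine–alkyne coupling the copper acetylide of 11 adds to iminium ion 12 formed from 9 and 10, creating the propargylic stereocentre as a racemate, which is acceptable because it is erased in step 9.

Step 6
Reactants: 13 N-allyl-1-[2-(benzyloxy)-3,4-dimethoxyphenyl]-4-(4-methoxyphenyl)-N-methylbut-3-yn-2-amine
Product: 14 1-[2-(benzyloxy)-3,4-dimethoxyphenyl]-4-(4-methoxyphenyl)-N-methylbut-3-yn-2-amine (racemic)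
Conditions: Pd(PPh3)4 (5 mol %), thiosalicylic acid, CH2Cl2, 35 °C
Reagents that add atoms: none
Why: Pd(PPh3)4 (zerovalent palladium) ionises the protonated allylamine to a π-allyl complex that is trapped irreversibly by the thiol of thiosalicylic acid (Tsuji–Trost-type N-deallylation), leaving the alkyne and benzyl ether untouched.

Step 7
Reactants: 14 1-[2-(benzyloxy)-3,4-dimethoxyphenyl]-4-(4-methoxyphenyl)-N-methylbut-3-yn-2-amine; 15 N,N'-di-Boc-S-methylisothiourea
Product: 16 N,N'-di-Boc-N''-methyl-N''-[1-(2-benzyloxy-3,4-dimethoxyphenyl)-4-(4-methoxyphenyl)but-3-yn-2-yl]guanidine (racemic)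
Conditions: HgCl2 (1.1 equiv), Et3N, DMF, 0 °C to rt
Reagents that add atoms: N,N'-di-Boc-S-methylisothiourea 15, CSC(=NC(=O)OC(C)(C)C)NC(=O)OC(C)(C)C
Why: Thiophilic activation of the isothiourea by HgCl2 (divalent mercury) lets even this hindered secondary amine displace methanethiolate by addition–elimination (mercury-promoted guanylation).

Step 8
Reactants: 16 N,N'-di-Boc-N''-methyl-N''-[1-(2-benzyloxy-3,4-dimethoxyphenyl)-4-(4-methoxyphenyl)but-3-yn-2-yl]guanidine
Product: 17 (Z)-4-(4-methoxybenzylidene) cyclic di-Boc guanidine: 2-iminoimidazolidine with N1-methyl, C2=N-Boc, N3-Boc, C4=CH(4-methoxyphenyl) of Z geometry and C5-[2-(benzyloxy)-3,4-dimethoxybenzyl] (racemic at C5)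
Conditions: AgNO3 (15 mol %), MeCN, rt, dark
Reagents that add atoms: none
Why: AgNO3 (monovalent silver) binds the alkyne as a π-acid, the carbamate N–H nitrogen of the guanidine adds anti to silver at the alkyne carbon next to C5, and protodemetalation of the vinylsilver species by the proton just released gives the Z-benzylidene and returns the catalyst. The closest known reaction is the silver-catalysed hydroamination of Boc-protected propargylguanidines to five-membered cyclic ene-guanidines, applied here to a new substrate. The one ring formed (N1, C2, N3, C4, C5) closes in the 5-exo-dig mode through the new N3–C4 bond. No stereocentre is created; the only stereochemical element is the Z alkene, fixed by the anti aminometalation, and the racemic C5 centre is untouched. The step needs 5-exo over 6-endo selectivity and N- over O-attack of a Boc carbonyl: the three-atom N–C–N tether reaches the proximal alkyne carbon without strain whereas 6-endo attack at the anisyl-bearing carbon must bend the alkyne inside the ring, and allylic strain from the N-methyl group in the planar acylguanidine turns the N–H nitrogen toward the triple bond. The electron-rich anisyl group, which polarises the alkyne toward the endo carbon, is the residual risk.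

Step 9
Reactants: 17 (Z)-4-(4-methoxybenzylidene) cyclic di-Boc guanidine
Product: 19 5-[2-(benzyloxy)-3,4-dimethoxybenzyl]-4-(4-methoxybenzyl)-1-methyl-1H-imidazol-2-amine, via ene-guanidine 18 (not isolated)
Conditions: TFA/CH2Cl2 1:4, 0 °C to rt; aq. NaHCO3
Reagents that add atoms: none
Why: Acidolysis removes both Boc groups to give ene-guanidine 18, which is protonated at the benzylidene carbon and loses the hydrogen on C5 (1,3-prototropic shift driven by aromatisation), turning the distal alkyne carbon into the CH2 of the 4-methoxybenzyl arm and erasing the C5 stereocentre.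

Step 10
Reactants: 19 5-[2-(benzyloxy)-3,4-dimethoxybenzyl]-4-(4-methoxybenzyl)-1-methyl-1H-imidazol-2-amine
Product: 20 6-{[2-amino-4-(4-methoxybenzyl)-1-methyl-1H-imidazol-5-yl]methyl}-2,3-dimethoxyphenol
Conditions: H2 (1 atm), 10 % Pd/C, MeOH, rt
Reagents that add atoms: none
Why: Catalytic hydrogenolysis cleaves the aryl benzyl ether C–O bond selectively, since no alkyne or alkene remains and the aromatic imidazole and methyl ethers are inert.

Step 11
Reactants: 20 6-{[2-amino-4-(4-methoxybenzyl)-1-methyl-1H-imidazol-5-yl]methyl}-2,3-dimethoxyphenol; 21 1-methylparabanic acid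
Product: 25 pyronaamidine, via silyl imidate 22 (not isolated), via silyl ether 23 (not isolated), via silylated pyronaamidine 24 (not isolated)
Conditions: 21, BSA, MeCN, 80 °C; add 20 pre-treated with BSA, toluene, 110 °C; then MeOH/H2O, rt
Reagents that add atoms: 1-methylparabanic acid 21, CN1C(=O)NC(=O)C1=O (BSA, CC(=N[Si](C)(C)C)O[Si](C)(C)C, supplies only the transient SiMe3 groups of 22 to 24)
Why: Silylation converts the N3–H/C4=O unit of 21 into silyl imidate 22, whose C4 is attacked by the exocyclic NH2 of the O-silylated amine 23 in an addition–elimination expelling Me3SiOH, and the aryl silyl ether of 24 is cleaved on aqueous methanolic work-up (the known condensation of 2-aminoimidazoles with silyl-activated 1-methylparabanic acid).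

**Compound list**

1 | 2,3-dimethoxyphenol | COc1cccc(O)c1OC | starting material
2 | allyl bromide | C=CCBr | starting material
3 | 1-(allyloxy)-2,3-dimethoxybenzene | C=CCOc1cccc(OC)c1OC | intermediate
4 | 6-allyl-2,3-dimethoxycyclohexa-2,4-dien-1-one (racemic, not isolated) | C=CCC1C=CC(OC)=C(OC)C1=O | intermediate
5 | 6-allyl-2,3-dimethoxyphenol | C=CCc1ccc(OC)c(OC)c1O | intermediate
6 | benzyl bromide | BrCc1ccccc1 | starting material
7 | 1-allyl-2-(benzyloxy)-3,4-dimethoxybenzene | C=CCc1ccc(OC)c(OC)c1OCc1ccccc1 | intermediate
8 | 3-[2-(benzyloxy)-3,4-dimethoxyphenyl]propane-1,2-diol (racemic, not isolated) | OCC(O)Cc1ccc(OC)c(OC)c1OCc1ccccc1 | intermediate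
9 | 2-[2-(benzyloxy)-3,4-dimethoxyphenyl]acetaldehyde | O=CCc1ccc(OC)c(OC)c1OCc1ccccc1 | intermediate
10 | N-allylmethylamine | CNCC=C | starting material
11 | 4-ethynylanisole | COc1ccc(C#C)cc1 | starting material
12 | N-allyl-N-methyl iminium ion of aldehyde 9 (not isolated) | C=CC[N+](C)=CCc1ccc(OC)c(OC)c1OCc1ccccc1 | intermediate
13 | N-allyl-1-[2-(benzyloxy)-3,4-dimethoxyphenyl]-4-(4-methoxyphenyl)-N-methylbut-3-yn-2-amine (racemic) | C=CCN(C)C(Cc1ccc(OC)c(OC)c1OCc1ccccc1)C#Cc1ccc(OC)cc1 | intermediate
14 | 1-[2-(benzyloxy)-3,4-dimethoxyphenyl]-4-(4-methoxyphenyl)-N-methylbut-3-yn-2-amine (racemic) | CNC(Cc1ccc(OC)c(OC)c1OCc1ccccc1)C#Cc1ccc(OC)cc1 | intermediate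
15 | N,N'-di-Boc-S-methylisothiourea | CSC(=NC(=O)OC(C)(C)C)NC(=O)OC(C)(C)C | starting material
16 | N,N'-di-Boc-N''-methyl-N''-[1-(2-benzyloxy-3,4-dimethoxyphenyl)-4-(4-methoxyphenyl)but-3-yn-2-yl]guanidine (racemic) | CN(C(=NC(=O)OC(C)(C)C)NC(=O)OC(C)(C)C)C(Cc1ccc(OC)c(OC)c1OCc1ccccc1)C#Cc1ccc(OC)cc1 | intermediate
17 | (Z)-4-(4-methoxybenzylidene) cyclic di-Boc guanidine (racemic at C5) | CN1C(=NC(=O)OC(C)(C)C)N(C(=O)OC(C)(C)C)/C(=C\c2ccc(OC)cc2)C1Cc1ccc(OC)c(OC)c1OCc1ccccc1 | intermediate
18 | (Z)-2-amino-5-[2-(benzyloxy)-3,4-dimethoxybenzyl]-4-(4-methoxybenzylidene)-1-methyl-4,5-dihydro-1H-imidazole (racemic, not isolated) | CN1C(N)=N/C(=C\c2ccc(OC)cc2)C1Cc1ccc(OC)c(OC)c1OCc1ccccc1 | intermediate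
19 | 5-[2-(benzyloxy)-3,4-dimethoxybenzyl]-4-(4-methoxybenzyl)-1-methyl-1H-imidazol-2-amine | Cn1c(N)nc(Cc2ccc(OC)cc2)c1Cc1ccc(OC)c(OC)c1OCc1ccccc1 | intermediate
20 | 6-{[2-amino-4-(4-methoxybenzyl)-1-methyl-1H-imidazol-5-yl]methyl}-2,3-dimethoxyphenol | Cn1c(N)nc(Cc2ccc(OC)cc2)c1Cc1ccc(OC)c(OC)c1O | intermediate
21 | 1-methylparabanic acid (1-methylimidazolidine-2,4,5-trione) | CN1C(=O)NC(=O)C1=O | starting material
22 | 1-methyl-4-(trimethylsilyloxy)-1H-imidazole-2,5-dione (silyl imidate, not isolated) | CN1C(=O)N=C(O[Si](C)(C)C)C1=O | intermediate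
23 | aryl trimethylsilyl ether of 20 (not isolated) | Cn1c(N)nc(Cc2ccc(OC)cc2)c1Cc1ccc(OC)c(OC)c1O[Si](C)(C)C | intermediate
24 | O-trimethylsilyl pyronaamidine (not isolated) | COc1ccc(Cc2nc(NC3=NC(=O)N(C)C3=O)n(C)c2Cc2ccc(OC)c(OC)c2O[Si](C)(C)C)cc1 | intermediate
25 | pyronaamidine | COc1ccc(Cc2nc(NC3=NC(=O)N(C)C3=O)n(C)c2Cc2ccc(OC)c(OC)c2O)cc1 | target

**Step count and risks**

Total step count: 11. Longest linear sequence: 11 steps (1 to 25); all other components are bought.

Steps most likely to fail:

1. Step 8. The 4-methoxyphenyl group polarises the silver-bound alkyne toward its aryl-bearing carbon, so 6-endo-dig closure, or attack by a Boc carbonyl oxygen with loss of the tert-butyl group, may compete with N3–C4 bond formation. Fallback, setting out from 16 and returning at 19: the Boc groups are removed first (TFA/CH2Cl2, 0 °C) to give the free N-methyl-N-propargylguanidine F1 as its trifluoroacetate salt, and F1 is then cyclised in the anionic manifold (Cs2CO3, MeCN, 60 °C). There the guanidine nitrogen should add to the unactivated aryl alkyne in the 5-exo mode usual for base-mediated cyclisations of N-propargyl guanidines, ureas and thioureas, with the vinyl anion developing on the aryl-bearing carbon. No carbamate oxygen is present, and base-mediated tautomerisation of the resulting ene-guanidine 18 should deliver 19 directly.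

2. Step 5. The enolisable arylacetaldehyde may be diverted into aldol self-condensation and air oxidation before the iminium ion is captured, and prolonged contact with CuBr may isomerise the propargylamine to an allene. Fallback, setting out from 9 and 11 and returning at 14: 11 is deprotonated (n-BuLi, THF, −78 °C) to lithium (4-methoxyphenyl)acetylide F2, which adds to 9 at −78 °C (CeCl3 if enolisation intervenes) to give the propargylic alcohol F3 after NH4Cl quench. Fukuyama–Mitsunobu reaction of F3 with N-methyl-2-nitrobenzenesulfonamide (PPh3, DIAD, THF) gives the sulfonamide F4, and thiophenol/K2CO3 in DMF removes the nosyl group to give 14, bypassing 13 and step 6.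

3. Step 11. The ring nitrogen or an incompletely silylated phenol may attack the silyl imidate, the imidate may hydrolyse prematurely, and the electron-rich free-phenol aminoimidazole may degrade oxidatively at 110 °C. Fallback, setting out from 19 and returning at 25: the condensation is run on the benzyl ether 19 with silyl imidate 22 (from 21 and BSA, toluene, 110 °C) to give O-benzylpyronaamidine F5, a non-phenolic compound that can be purified. The benzyl ether of F5 is then removed by hydrogenolysis (H2, 10 % Pd/C, EtOAc/MeOH, rt), under which the amidine-type C=N of the dehydrohydantoin is not expected to be reduced, giving 25.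

**Further compounds**

F1 | step 8 | N-methyl-N-[1-(2-benzyloxy-3,4-dimethoxyphenyl)-4-(4-methoxyphenyl)but-3-yn-2-yl]guanidine (racemic) | CN(C(N)=N)C(Cc1ccc(OC)c(OC)c1OCc1ccccc1)C#Cc1ccc(OC)cc1
F2 | step 5 | lithium (4-methoxyphenyl)acetylide | [Li]C#Cc1ccc(OC)cc1
F3 | step 5 | 1-[2-(benzyloxy)-3,4-dimethoxyphenyl]-4-(4-methoxyphenyl)but-3-yn-2-ol (racemic) | OC(Cc1ccc(OC)c(OC)c1OCc1ccccc1)C#Cc1ccc(OC)cc1
F4 | step 5 | N-{1-[2-(benzyloxy)-3,4-dimethoxyphenyl]-4-(4-methoxyphenyl)but-3-yn-2-yl}-N-methyl-2-nitrobenzenesulfonamide (racemic) | CN(C(Cc1ccc(OC)c(OC)c1OCc1ccccc1)C#Cc1ccc(OC)cc1)S(=O)(=O)c1ccccc1[N+](=O)[O-]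
F5 | step 11 | O-benzylpyronaamidine | COc1ccc(Cc2nc(NC3=NC(=O)N(C)C3=O)n(C)c2Cc2ccc(OC)c(OC)c2OCc2ccccc2)cc1
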